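## Retrosynthetic overview
1. The dialdehyde comes from a double Swern oxidation of the 11,12-diol. C12–O comes from allylic oxidation. C11–O and the C9 center come from α-face hydroboration of a drima-7,9(11)-diene. The coumarate is built on the 1β-alcohol from acryloyl chloride and 4-iodophenol (Heck).
2. Ring B comes from ring-closing enyne metathesis between the C5 allyl and the C10 propynyl group of a ring A ketone. The CH2 terminus of the allyl group ends up as C11.
3. Ring A and the quaternary C10 come from a ring enlargement. C5 shifts from C1 to a tertiary propargylic C10 in a cyclopentanol (key step, five- to six-membered ring).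
4. The cyclopentanol comes from acetyl-anion addition to (S)-2-allyl-3,3-dimethylcyclopentanone. That ketone comes from 3-methylcyclopentenone, MeMgBr and allyl chloroformate; decarboxylative asymmetric allylation sets C5.
5. Ring order: cyclopentane (bought), then ring A (enlargement), then ring B (metathesis).

Assumption: the antipode of the Trost ligand that gives the S ketone is used in step 2 (a test run shows the sense); drimane numbering C1–C12 is used for all carbons, also in the monocyclic precursors.

## Route

Step 1
Reactants: 1 3-methylcyclopent-2-en-1-one; 2 methylmagnesium bromide; 3 allyl chloroformate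
Product: 5 allyl 3,3-dimethylcyclopent-1-en-1-yl carbonate, via bromomagnesium enolate 4 (not isolated)
Conditions: 2 (1.2 equiv), CuBr·SMe2 (10 mol %), THF, −40 °C; then DMPU, 3, −78 °C → rt
Reagents that add atoms: none
Why: Copper-catalysed conjugate addition builds the gem-dimethyl carbon C4 and gives a regiodefined enolate (C1=C5), which the DMPU-solvated magnesium enolate O-acylates with the chloroformate (enolate trapping); no stereocenter is formed.

Step 2
Reactants: 5 allyl 3,3-dimethylcyclopent-1-en-1-yl carbonate
Product: 6 (S)-2-allyl-3,3-dimethylcyclopentan-1-one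
Conditions: Pd2(dba)3·CHCl3 (2.5 mol %), ANDEN-phenyl Trost ligand (5.5 mol %, antipode chosen for the S configuration at C5), 1,4-dioxane, rt
Reagents that add atoms: none
Why: In this decarboxylative asymmetric allylic alkylation (Tsuji–Trost type), zerovalent palladium ionises the carbonate, CO2 leaves, and the enolate/π-allyl ion pair recombines inside the chiral pocket under neutral conditions, which sets C5 (S), while the neighbouring quaternary carbon suppresses racemisation and double allylation.

Step 3
Reactants: 6 (S)-2-allyl-3,3-dimethylcyclopentan-1-one; 7 ethyl vinyl ether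
Product: 10 1-[(1R,2S)-2-allyl-1-hydroxy-3,3-dimethylcyclopentyl]ethan-1-one, via 1-ethoxyvinyllithium 8 (not isolated), via lithium alkoxide adduct 9 (not isolated)
Conditions: 7, t-BuLi, THF, −78 → 0 °C; 6, −78 °C; then 1 M HCl, THF, 0 °C
Reagents that add atoms: water O
Why: The acyl-anion equivalent adds 1,2 to the ketone from the face opposite the allyl group, which sets C1 (R, OH cis to allyl), and mild acid hydrolysis of the enol ether unmasks the methyl ketone that carries C10 and its methyl group.

Step 4
Reactants: 10 1-[(1R,2S)-2-allyl-1-hydroxy-3,3-dimethylcyclopentyl]ethan-1-one; 11 prop-1-yn-1-ylmagnesium bromide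
Product: 14 (2S,3S)-3-allyl-2,4,4-trimethyl-2-(prop-1-yn-1-yl)cyclohexan-1-one, via bis(bromomagnesium) dialkoxide 12 (not isolated), via propargylic mesylate 13 (not isolated)
Conditions: 11 (2.05 equiv), THF–CH2Cl2, −78 → 0 °C; then MsCl (1.3 equiv), −78 °C → rt
Reagents that add atoms: none
Why: Proposed new method: one-flask alkynylative ring enlargement, in which the first equivalent of 11 forms the magnesium alkoxide of 10 and its five-membered O–Mg–O chelate steers the second equivalent to the ketone face flanked by C2H2 (Cram chelate addition, C10 R in 12); MsCl then sulfonylates the less crowded propargylic alkoxide, and in 13 the magnesium bridge between the C1 alkoxide and the sulfonate holds the two oxygens gauche, so epoxide closure is shut off and the C1–C5 bond lies antiperiplanar to the leaving group in the least crowded rotamer; push from the alkoxide and pull from magnesium then drive a stereospecific 1,2-shift of the more substituted ring carbon C5 (retention at C5, inversion at C10) onto the tertiary propargylic carbon, which enlarges the five-membered ring to ring A through a chair-like transition state with the slim alkynyl group axial, so both the stereospecific path and the steric bias place propynyl trans and methyl cis to the allyl chain (C10 S); the closest known reaction types are the ring enlargement of magnesium halohydrinates of 1-(α-halobenzyl)cycloalkanols and the semipinacol shift of 2-sulfonyloxy alcohols, neither of which has been shown for a tertiary propargylic terminus, for an unstrained cyclopentanol of this kind, or in one flask with the carbonyl addition.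

Step 5
Reactants: 14 (2S,3S)-3-allyl-2,4,4-trimethyl-2-(prop-1-yn-1-yl)cyclohexan-1-one
Product: 15 (5S,10S)-drima-7,9(11)-dien-1-one
Conditions: second-generation Grubbs catalyst (10 mol %), ethene (1 atm), toluene, 80 °C
Reagents that add atoms: none
Why: In this ring-closing enyne metathesis under ethene, the ruthenium methylidene adds to the alkyne with the metal on the less hindered methyl-bearing C8 and CH2 on neopentyl C9, the vinylcarbene closes onto the allyl group to give the C7=C8 bond of the six-membered ring B, the trans-diequatorial chains disfavour the strained trans-hydrindene from the other closure, and no stereocenter is touched.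

Step 6
Reactants: 15 (5S,10S)-drima-7,9(11)-dien-1-one
Product: 16 (1R,5S,10S)-drima-7,9(11)-dien-1-ol
Conditions: NaBH4, MeOH, 0 °C
Reagents that add atoms: none
Why: In this borohydride ketone reduction the hydride enters axially from the α face, opposite the axial C10 methyl group, which gives the equatorial 1β-alcohol (C1 R).

Step 7
Reactants: 16 (1R,5S,10S)-drima-7,9(11)-dien-1-ol; 17 acryloyl chloride
Product: 18 (1R,5S,10S)-drima-7,9(11)-dien-1-yl acrylate
Conditions: 17, Et3N, DMAP (cat.), BHT (trace), CH2Cl2, 0 °C → rt
Reagents that add atoms: none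
Why: DMAP-catalysed O-acylation of the only hydroxyl group with a small, reactive acid chloride copes with the neopentyl position and keeps the C1 configuration.

Step 8
Reactants: 18 (1R,5S,10S)-drima-7,9(11)-dien-1-yl acrylate; 19 4-iodophenol
Product: 20 (1R,5S,10S)-drima-7,9(11)-dien-1-yl (E)-3-(4-hydroxyphenyl)acrylate
Conditions: 19, Pd(OAc)2 (5 mol %), P(o-tol)3 (10 mol %), Et3N, MeCN, 80 °C
Reagents that add atoms: none
Why: In this Mizoroki–Heck arylation the arylpalladium species inserts far faster into the electron-poor terminal acrylate than into the hindered diene, syn insertion and syn β-hydride elimination give the E alkene, and the free phenol is tolerated.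

Step 9
Reactants: 20 (1R,5S,10S)-drima-7,9(11)-dien-1-yl (E)-3-(4-hydroxyphenyl)acrylate
Product: 22 (1R,5S,9S,10S)-11-hydroxydrim-7-en-1-yl (E)-3-(4-hydroxyphenyl)acrylate, via bis(9-BBN) adduct 21 (not isolated)
Conditions: 9-BBN (3 equiv), THF, 0 → 40 °C; then 30 % H2O2, pH 7 phosphate buffer, 0 °C
Reagents that add atoms: hydrogen peroxide OO
Why: In this hydroboration–oxidation boron goes to the open CH2 terminus of the exocyclic alkene (faster than the trisubstituted ring alkene or the electron-poor cinnamate) and hydrogen reaches C9 from the α face opposite the axial C10 methyl, which sets 9α-H with an equatorial CH2OH, while the phenol is only masked as a borinate until work-up.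

Step 10
Reactants: 22 (1R,5S,9S,10S)-11-hydroxydrim-7-en-1-yl (E)-3-(4-hydroxyphenyl)acrylate
Product: 23 (1R,5S,9S,10S)-11,12-dihydroxydrim-7-en-1-yl (E)-3-(4-hydroxyphenyl)acrylate
Conditions: SeO2 (20 mol %), t-BuOOH, CH2Cl2, 0 °C → rt, stopped at the alcohol stage
Reagents that add atoms: tert-butyl hydroperoxide CC(C)(C)OO
Why: Selenium dioxide allylic oxidation attacks the more substituted alkene end and there the methyl group cis to H7 (C12), the site established for drimenol-type alkenes, and no stereocenter changes.

Step 11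
Reactants: 23 (1R,5S,9S,10S)-11,12-dihydroxydrim-7-en-1-yl (E)-3-(4-hydroxyphenyl)acrylate
Product: 27 1β-(E)-p-coumaroyloxypolygodial (target), via tris(trimethylsilyl) ether 24 (not isolated), via bis(alkoxysulfonium) chloride 25 (not isolated), via aryl silyl ether dialdehyde 26 (not isolated)
Conditions: TMSCl, Et3N, CH2Cl2, 0 °C, filter and concentrate; (COCl)2, DMSO, CH2Cl2, −78 → −35 °C; Et3N, −78 → 0 °C; pH 5 aqueous work-up
Reagents that add atoms: none
Why: In this Swern oxidation of silyl ethers the transient silylation shields the phenol, the two primary silyl ethers exchange directly with the chlorosulfonium salt so both carbinols are activated before base is added (no lactol or lactone), the low temperature preserves the base-labile C9 center, and the mild aqueous work-up frees the phenol.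

## Compound list
1 | 3-methylcyclopent-2-en-1-one | CC1=CC(=O)CC1 | starting material
2 | methylmagnesium bromide | C[Mg]Br | starting material
3 | allyl chloroformate | C=CCOC(=O)Cl | starting material
4 | bromomagnesium 3,3-dimethylcyclopent-1-en-1-olate | CC1(C)CCC(O[Mg]Br)=C1 | intermediate
5 | allyl 3,3-dimethylcyclopent-1-en-1-yl carbonate | C=CCOC(=O)OC1=CC(C)(C)CC1 | intermediate
6 | (S)-2-allyl-3,3-dimethylcyclopentan-1-one | CC1(C)CCC(=O)[C@H]1CC=C | intermediate
7 | ethyl vinyl ether | C=COCC | starting material
8 | 1-ethoxyvinyllithium | C=C([Li])OCC | intermediate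
9 | lithium (1R,2S)-2-allyl-1-(1-ethoxyvinyl)-3,3-dimethylcyclopentan-1-olate | CC1(C)CC[C@](O[Li])(C(=C)OCC)[C@H]1CC=C | intermediate
10 | 1-[(1R,2S)-2-allyl-1-hydroxy-3,3-dimethylcyclopentyl]ethan-1-one (OH cis, acetyl trans to allyl) | CC1(C)CC[C@](O)(C(C)=O)[C@H]1CC=C | intermediate
11 | prop-1-yn-1-ylmagnesium bromide | CC#C[Mg]Br | starting material
12 | bis(bromomagnesium) salt of (R)-2-[(1R,2S)-2-allyl-1-hydroxy-3,3-dimethylcyclopentyl]pent-3-yn-2-ol | CC1(C)CC[C@](O[Mg]Br)([C@](C)(O[Mg]Br)C#CC)[C@H]1CC=C | intermediate
13 | C10 methanesulfonate of 12 (C1 bromomagnesium alkoxide kept) | CC1(C)CC[C@](O[Mg]Br)([C@](C)(OS(C)(=O)=O)C#CC)[C@H]1CC=C | intermediate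
14 | (2S,3S)-3-allyl-2,4,4-trimethyl-2-(prop-1-yn-1-yl)cyclohexan-1-one (propynyl trans, methyl cis to allyl) | CC1(C)CCC(=O)[C@](C)(C#CC)[C@H]1CC=C | intermediate
15 | (5S,10S)-drima-7,9(11)-dien-1-one = (4aS,8aS)-4,4,7,8a-tetramethyl-8-methylidene-3,4,4a,5,8,8a-hexahydronaphthalen-1(2H)-one | CC1(C)CCC(=O)[C@]2(C)C(=C)C(C)=CC[C@@H]12 | intermediate
16 | (1R,5S,10S)-drima-7,9(11)-dien-1-ol (1β, equatorial OH) | CC1(C)CC[C@@H](O)[C@]2(C)C(=C)C(C)=CC[C@@H]12 | intermediate
17 | acryloyl chloride | C=CC(=O)Cl | starting material
18 | (1R,5S,10S)-drima-7,9(11)-dien-1-yl acrylate | CC1(C)CC[C@@H](OC(=O)C=C)[C@]2(C)C(=C)C(C)=CC[C@@H]12 | intermediate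
19 | 4-iodophenol | Oc1ccc(I)cc1 | starting material
20 | (1R,5S,10S)-drima-7,9(11)-dien-1-yl (E)-3-(4-hydroxyphenyl)acrylate | CC1(C)CC[C@@H](OC(=O)/C=C/c2ccc(O)cc2)[C@]2(C)C(=C)C(C)=CC[C@@H]12 | intermediate
21 | C11-(9-BBN) borane and phenol O-(9-BBN) borinate of 20 (9α-H) | CC1(C)CC[C@@H](OC(=O)/C=C/c2ccc(OB3C4CCCC3CCC4)cc2)[C@]2(C)[C@@H](CB3C4CCCC3CCC4)C(C)=CC[C@@H]12 | intermediate
22 | (1R,5S,9S,10S)-11-hydroxydrim-7-en-1-yl (E)-3-(4-hydroxyphenyl)acrylate | CC1(C)CC[C@@H](OC(=O)/C=C/c2ccc(O)cc2)[C@]2(C)[C@@H](CO)C(C)=CC[C@@H]12 | intermediate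
23 | (1R,5S,9S,10S)-11,12-dihydroxydrim-7-en-1-yl (E)-3-(4-hydroxyphenyl)acrylate | CC1(C)CC[C@@H](OC(=O)/C=C/c2ccc(O)cc2)[C@]2(C)[C@@H](CO)C(CO)=CC[C@@H]12 | intermediate
24 | tris(trimethylsilyl) ether of 23 | CC1(C)CC[C@@H](OC(=O)/C=C/c2ccc(O[Si](C)(C)C)cc2)[C@]2(C)[C@@H](CO[Si](C)(C)C)C(CO[Si](C)(C)C)=CC[C@@H]12 | intermediate
25 | 11,12-bis(dimethylsulfonio-oxy) dichloride (phenol still silylated) | CC1(C)CC[C@@H](OC(=O)/C=C/c2ccc(O[Si](C)(C)C)cc2)[C@]2(C)[C@@H](CO[S+](C)C)C(CO[S+](C)C)=CC[C@@H]12.[Cl-].[Cl-] | intermediate
26 | phenol O-trimethylsilyl ether of 27 | CC1(C)CC[C@@H](OC(=O)/C=C/c2ccc(O[Si](C)(C)C)cc2)[C@]2(C)[C@@H](C=O)C(C=O)=CC[C@@H]12 | intermediate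
27 | 1β-(E)-p-coumaroyloxypolygodial, (1R,5S,9R,10S) = [(1R,4aS,8R,8aS)-7,8-diformyl-4,4,8a-trimethyl-1,2,3,4,4a,5,8,8a-octahydronaphthalen-1-yl] (E)-3-(4-hydroxyphenyl)prop-2-enoate | CC1(C)CC[C@@H](OC(=O)/C=C/c2ccc(O)cc2)[C@]2(C)[C@@H](C=O)C(C=O)=CC[C@@H]12 | target

## Step count and risks
Total step count: 11. Longest linear sequence: 11.

**Step 4 (the proposed new step).**
- Risks: sulfonylation at the C1 alkoxide, elimination to the enyne, epoxide closure, or migration of C2 in place of C5.
- The fallback uses known chemistry. It sets out from 10 and comes back at 14.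
- 10 is treated with 11 as before, but dialkoxide 12 is quenched with water and the diol (R)-2-[(1R,2S)-2-allyl-1-hydroxy-3,3-dimethylcyclopentyl]pent-3-yn-2-ol F1 is isolated.
- F1 is then stirred with HC(OMe)3 and catalytic BF3·OEt2 in CH2Cl2 at −20 °C. This is the established orthoester-mediated pinacol rearrangement.
- The spiro 2-methoxy-1,3-dioxolane F2 forms and ionises to a dioxolanylium ion. That ion opens at the propargylic C–O bond while C5 migrates, giving 14 under water-free conditions that close off the enone (Meyer–Schuster) path.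

**Step 5.**
- Risks: the hindered internal alkyne may react slowly, or the alkylidene formed first at the allyl group may close onto C9 to give the five-membered ring diene.
- The fallback sets out from 14 and comes back at 15. It separates the two bond-forming events.
- An intermolecular cross enyne metathesis of 14 with ethene (4 atm, second-generation Hoveyda–Grubbs catalyst, toluene, 80 °C) gives the triene (2S,3S)-3-allyl-2,4,4-trimethyl-2-(3-methylbuta-1,3-dien-2-yl)cyclohexan-1-one F3, which is isolated.
- A separate diene–ene ring-closing metathesis under argon then closes ring B.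
- In F3 only the C8 methylene is accessible, because the C9 methylene is neopentyl. Ring size is therefore decided by sterics alone.

**Step 9.**
- Risks: slow hydroboration next to C10 and the 1β-ester, or attack of the borane on the cinnamate.
- The fallback sets out from 16 and comes back at 22. It moves the hydroboration ahead of the ester.
- 16 is hydroborated (9-BBN, then H2O2/NaOH) to (1R,5S,9S,10S)-drim-7-ene-1,11-diol F4.
- The primary alcohol is silylated selectively (TESCl, imidazole, −20 °C) to the 11-O-triethylsilyl ether F5.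
- F5 is acylated with 17 to the acrylate F6.
- Heck coupling with 19 gives the coumarate F7.
- PPTS in MeOH removes the silyl group to give 22.

## Further compounds
F1 | step 4 | (R)-2-[(1R,2S)-2-allyl-1-hydroxy-3,3-dimethylcyclopentyl]pent-3-yn-2-ol | CC1(C)CC[C@](O)([C@](C)(O)C#CC)[C@H]1CC=C
F2 | step 4 | spiro 2-methoxy-1,3-dioxolane (cyclic orthoformate) of F1, orthoester carbon unassigned | CC1(C)CC[C@@]2(OC(OC)O[C@]2(C)C#CC)[C@H]1CC=C
F3 | step 5 | (2S,3S)-3-allyl-2,4,4-trimethyl-2-(3-methylbuta-1,3-dien-2-yl)cyclohexan-1-one | CC1(C)CCC(=O)[C@](C)(C(=C)C(C)=C)[C@H]1CC=C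
F4 | step 9 | (1R,5S,9S,10S)-drim-7-ene-1,11-diol | CC1(C)CC[C@@H](O)[C@]2(C)[C@@H](CO)C(C)=CC[C@@H]12
F5 | step 9 | (1R,5S,9S,10S)-11-(triethylsilyloxy)drim-7-en-1-ol | CC1(C)CC[C@@H](O)[C@]2(C)[C@@H](CO[Si](CC)(CC)CC)C(C)=CC[C@@H]12
F6 | step 9 | (1R,5S,9S,10S)-11-(triethylsilyloxy)drim-7-en-1-yl acrylate | CC1(C)CC[C@@H](OC(=O)C=C)[C@]2(C)[C@@H](CO[Si](CC)(CC)CC)C(C)=CC[C@@H]12
F7 | step 9 | (1R,5S,9S,10S)-11-(triethylsilyloxy)drim-7-en-1-yl (E)-3-(4-hydroxyphenyl)acrylate | CC1(C)CC[C@@H](OC(=O)/C=C/c2ccc(O)cc2)[C@]2(C)[C@@H](CO[Si](CC)(CC)CC)C(C)=CC[C@@H]12
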